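**Plan**

1. The quinone ring is numbered C1 (C=O next to the ring CH), C2 (OMe), C3 (OMe), C4 (C=O), C5 (chromanyl), C6 (H). The retrosynthesis cuts C1–C2 first (closure of the quinone ring), then C3–C4 (dimethoxyvinyl arm onto a carbonyl), then C1–C6 and C4–C5 (ketene + alkyne), then the alkyne carbon (one-carbon homologation of an aldehyde) and the pyran ring (salicylaldehyde + acrylonitrile).
2. Enabling feature: C1, C6, C5 and C4 are stored as a strained cyclobutenone with an extra C1–C4 bond that is not in the target, and the C2(OMe)=C3(OMe) edge is a 1,2-dimethoxyvinyl arm on the carbinol carbon C4. Heat cleaves C1–C4 to a ketene at C1, which closes onto C2; the carbinol oxygen becomes the C4 quinone oxygen.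
3. Forward order of rings: benzene ring (bought) → pyran ring (steps 2–4) → ethynyl handle (steps 5–7) → temporary four-membered ring (steps 8–9) → arm attached (step 10) → quinone ring (step 11).
4. Stereochemistry: the only stereocenter, chroman C3 (S in the target), is set in step 4 by catalyst-controlled asymmetric hydrogenation and is only carried afterwards; no later step creates a lasting stereocenter.

Key step: step 11

Assumption: (E)-1,2-dimethoxyethene (14) is used as the pure E isomer, fractionated from the E/Z mixture, because only its lithio derivative has lithium syn to the β-methoxy group and should resist loss of lithium methoxide.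

**Route**

Step 1
Reactants: 1 2,3,4-trimethoxyphenol
Product: 2 2-hydroxy-3,4,5-trimethoxybenzaldehyde
Conditions: MgCl2, Et3N, (CH2O)n, MeCN, reflux
Reagents that add atoms: paraformaldehyde (as formaldehyde, C=O)
Why: Magnesium phenoxide-directed ortho-formylation (Casnati–Skattebøl) should attack the single free ortho position, a second formaldehyde taking up the hydride.

Step 2
Reactants: 2 2-hydroxy-3,4,5-trimethoxybenzaldehyde; 3 acrylonitrile
Product: 4 6,7,8-trimethoxy-2H-chromene-3-carbonitrile
Conditions: DABCO (30 mol %), neat 3, 80 °C
Reagents that add atoms: none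
Why: The DABCO-promoted Baylis–Hillman-type addition of acrylonitrile to a salicylaldehyde, followed by oxa-Michael closure and loss of water, is the standard annulation to 3-cyano-2H-chromenes and builds the pyran ring.

Step 3
Reactants: 4 6,7,8-trimethoxy-2H-chromene-3-carbonitrile
Product: 5 6,7,8-trimethoxy-2H-chromene-3-carboxylic acid
Conditions: 10% aq. NaOH, reflux; then aq. HCl
Reagents that add atoms: sodium hydroxide ([Na+].[OH-]); water (O)
Why: Alkaline hydrolysis of the conjugated nitrile through the amide should give the carboxylate, freed on acidification; the aryl and allyl ethers are inert to hydroxide.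

Step 4
Reactants: 5 6,7,8-trimethoxy-2H-chromene-3-carboxylic acid
Product: 6 (R)-6,7,8-trimethoxychromane-3-carboxylic acid
Conditions: H2 (6 atm), [Ir(COD)(SIPHOX)][B(3,5-(CF3)2C6H3)4] (1 mol %; SIPHOX = spirobiindane phosphine–oxazoline ligand, the antipode that gives the R acid), Et3N (0.5 equiv), MeOH, rt
Reagents that add atoms: none
Why: Carboxylate-directed iridium-catalysed asymmetric hydrogenation of a trisubstituted α,β-unsaturated acid should set C3 under catalyst control, the chiral P,N ligand choosing the face of hydrogen delivery; the ee can be raised by crystallisation if needed.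

Step 5
Reactants: 6 (R)-6,7,8-trimethoxychromane-3-carboxylic acid
Product: 7 (S)-(6,7,8-trimethoxychroman-3-yl)methanol
Conditions: BH3·SMe2, THF, 0 °C → rt; MeOH
Reagents that add atoms: none
Why: Borane reduces the carboxylic acid through the acyloxyborane without touching the stereocenter (the descriptor changes only by priority).

Step 6
Reactants: 7 (S)-(6,7,8-trimethoxychroman-3-yl)methanol
Product: 8 (R)-6,7,8-trimethoxychromane-3-carbaldehyde
Conditions: Dess–Martin periodinane, CH2Cl2, 0 °C → rt; used at once
Reagents that add atoms: none
Why: Dess–Martin oxidation is non-basic, which should avoid enolisation and retro-oxa-Michael opening of this β-aryloxy aldehyde.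

Step 7
Reactants: 8 (R)-6,7,8-trimethoxychromane-3-carbaldehyde
Product: 9 (S)-3-ethynyl-6,7,8-trimethoxychromane
Conditions: TMSCHN2, n-BuLi, THF, −78 °C → 0 °C; aq. NH4Cl
Reagents that add atoms: trimethylsilyldiazomethane (C[Si](C)(C)C=[N+]=[N-])
Why: Colvin rearrangement (addition of lithiated TMS-diazomethane, Peterson elimination, loss of N2, 1,2-hydride shift of the alkylidene carbene) should give the terminal alkyne; addition at −78 °C should outrun enolisation, so the α-center is kept.

Step 8
Reactants: 9 (S)-3-ethynyl-6,7,8-trimethoxychromane; 10 trichloroacetyl chloride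
Product: 12 4,4-dichloro-3-[(S)-6,7,8-trimethoxychroman-3-yl]cyclobut-2-en-1-one, via dichloroketene 11 (not isolated)
Conditions: Zn–Cu couple, Et2O–DME, rt, slow addition of 10; crude product used directly
Reagents that add atoms: none
Why: Zinc dechlorination gives dichloroketene, whose thermal [2+2] cycloaddition to a terminal alkyne places the ketene carbonyl carbon on the unsubstituted terminus, so CCl2 ends next to the carbon bearing the chromanyl group.

Step 9
Reactants: 12 4,4-dichloro-3-[(S)-6,7,8-trimethoxychroman-3-yl]cyclobut-2-en-1-one
Product: 13 3-[(S)-6,7,8-trimethoxychroman-3-yl]cyclobut-3-ene-1,2-dione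
Conditions: AgOCOCF3 (2.2 equiv), THF–H2O, 0 °C → rt, dark
Reagents that add atoms: water (O)
Why: Silver-assisted ionisation of the allylic gem-dichloride to a chlorocyclobutenyl cation, capture by water and loss of HCl is the halocyclobutenone-to-cyclobutenedione hydrolysis, run here without strong acid to spare the trimethoxyarene.

Step 10
Reactants: 13 3-[(S)-6,7,8-trimethoxychroman-3-yl]cyclobut-3-ene-1,2-dione; 14 (E)-1,2-dimethoxyethene
Product: 16 4-[(E)-1,2-dimethoxyethenyl]-4-hydroxy-3-[(S)-6,7,8-trimethoxychroman-3-yl]cyclobut-2-en-1-one (both carbinol epimers), via lithio-(E)-1,2-dimethoxyethene 15 (not isolated)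
Conditions: 14, t-BuLi, THF, −78 → −30 °C; then added to 13, THF, −78 °C; aq. NH4Cl at −78 °C; crude product used directly
Reagents that add atoms: none
Why: α-Lithiation of the enol ether and 1,2-addition of the alkenyllithium to a cyclobutenedione is the usual entry to Moore substrates; the carbonyl next to the chromanyl-bearing carbon should be the more electrophilic one because the other is the end of a β-alkyl enone, and the new carbinol center forms as both epimers, which step 11 flattens.

Step 11
Reactants: 16 4-[(E)-1,2-dimethoxyethenyl]-4-hydroxy-3-[(S)-6,7,8-trimethoxychroman-3-yl]cyclobut-2-en-1-one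
Product: 20 abruquinone B [(S)-2,3-dimethoxy-5-(6,7,8-trimethoxychroman-3-yl)cyclohexa-2,5-diene-1,4-dione], via dienylketene 17 (not isolated), via cyclohexadienone 18 (not isolated), via hydroquinone 19 (not isolated)
Conditions: PhMe (degassed), 100–110 °C; then Ag2O, rt
Reagents that add atoms: none
Why: Heating should open the cyclobutenone by a thermal 4π-conrotatory electrocyclic reaction that cleaves the temporary C1–C4 bond, the carbinol hydroxyl rotating outward and the dimethoxyvinyl arm inward, so that in dienylketene 17 the ketene carbon C1 and the methoxy-bearing vinyl terminus C2 are cis across C4=C5. A thermal 6π-disrotatory electrocyclisation then joins C1 to C2 and closes the six-membered carbocycle as dienone 18; the sp-hybridised ketene carbon has no inward substituent, so the inward methoxy group on C2 should be tolerated. Enolisation gives hydroquinone 19, which Ag2O dehydrogenates to the quinone. The closest known reaction type is the Moore rearrangement of 4-alkenyl-4-hydroxycyclobutenones to hydroquinones and quinones. The only new sp3 center (C2 of 18) is lost on aromatisation, so no stereocenter is created, and chroman C3 is a spectator under these neutral, base-free conditions. The step needs the torquoselectivity of the ring opening, which the donor hydroxyl on C4 secures, and cyclisation of the ketene in preference to dimerisation, which the adjacent electron-rich enol ether terminus secures.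

**Compound list**

1 | 2,3,4-trimethoxyphenol | COc1ccc(O)c(OC)c1OC | starting material
2 | 2-hydroxy-3,4,5-trimethoxybenzaldehyde | COc1cc(C=O)c(O)c(OC)c1OC | intermediate
3 | acrylonitrile | C=CC#N | starting material
4 | 6,7,8-trimethoxy-2H-chromene-3-carbonitrile | N#CC1=Cc2cc(OC)c(OC)c(OC)c2OC1 | intermediate
5 | 6,7,8-trimethoxy-2H-chromene-3-carboxylic acid | OC(=O)C1=Cc2cc(OC)c(OC)c(OC)c2OC1 | intermediate
6 | (R)-6,7,8-trimethoxychromane-3-carboxylic acid | OC(=O)[C@H]1COc2c(cc(OC)c(OC)c2OC)C1 | intermediate
7 | (S)-(6,7,8-trimethoxychroman-3-yl)methanol | OC[C@H]1COc2c(cc(OC)c(OC)c2OC)C1 | intermediate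
8 | (R)-6,7,8-trimethoxychromane-3-carbaldehyde | O=C[C@H]1COc2c(cc(OC)c(OC)c2OC)C1 | intermediate
9 | (S)-3-ethynyl-6,7,8-trimethoxychromane | C#C[C@H]1COc2c(cc(OC)c(OC)c2OC)C1 | intermediate
10 | trichloroacetyl chloride | ClC(Cl)(Cl)C(Cl)=O | starting material
11 | dichloroketene (formed in the flask) | ClC(Cl)=C=O | intermediate
12 | 4,4-dichloro-3-[(S)-6,7,8-trimethoxychroman-3-yl]cyclobut-2-en-1-one | O=C1C=C([C@H]2COc3c(cc(OC)c(OC)c3OC)C2)C1(Cl)Cl | intermediate
13 | 3-[(S)-6,7,8-trimethoxychroman-3-yl]cyclobut-3-ene-1,2-dione | O=C1C=C([C@H]2COc3c(cc(OC)c(OC)c3OC)C2)C1=O | intermediate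
14 | (E)-1,2-dimethoxyethene | CO/C=C/OC | starting material
15 | [(E)-1,2-dimethoxyethenyl]lithium, lithium cis to the β-methoxy group (formed in the flask) | CO/C=C(/OC)[Li] | intermediate
16 | 4-[(E)-1,2-dimethoxyethenyl]-4-hydroxy-3-[(S)-6,7,8-trimethoxychroman-3-yl]cyclobut-2-en-1-one, both carbinol epimers | CO/C=C(/OC)C1(O)C(=CC1=O)[C@H]1COc2c(cc(OC)c(OC)c2OC)C1 | intermediate
17 | dienylketene: 4-hydroxy-5,6-dimethoxy-3-[(S)-6,7,8-trimethoxychroman-3-yl]hexa-1,3,5-trien-1-one, ketene carbon and dimethoxyvinyl group cis across the central C=C (formed in the flask) | O=C=C/C([C@H]1COc2c(cc(OC)c(OC)c2OC)C1)=C(/O)\C(OC)=C/OC | intermediate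
18 | 4-hydroxy-5,6-dimethoxy-3-[(S)-6,7,8-trimethoxychroman-3-yl]cyclohexa-2,4-dien-1-one, both C6 epimers (formed in the flask) | O=C1C=C([C@H]2COc3c(cc(OC)c(OC)c3OC)C2)C(O)=C(OC)C1OC | intermediate
19 | 2,3-dimethoxy-5-[(S)-6,7,8-trimethoxychroman-3-yl]benzene-1,4-diol (formed in the flask) | COc1c(OC)c(O)c([C@H]2COc3c(cc(OC)c(OC)c3OC)C2)cc1O | intermediate
20 | abruquinone B, (S)-2,3-dimethoxy-5-(6,7,8-trimethoxychroman-3-yl)cyclohexa-2,5-diene-1,4-dione | COC1=C(OC)C(=O)C([C@H]2COc3c(cc(OC)c(OC)c3OC)C2)=CC1=O | target

**Step count and risks**

Total steps: 11. Longest linear sequence: 11 steps (1 → 20).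

Steps most likely to fail:

1. Step 10. The lithium reagent may be lost by elimination of lithium methoxide before it adds. It may also add in conjugate fashion to the unsubstituted ring carbon, or act as a base at the chroman C3–H and erode the ee. Addition at the other carbonyl would be harmless, since that adduct should give the same quinone in step 11, though by closing the C4–C3 bond instead of C1–C2. Fallback: set out from alkyne 9 and move both methoxy groups onto the four-membered ring. Markovnikov addition of HI (NaI, TMSCl, H2O, MeCN, rt) should give (R)-3-(1-iodoethenyl)-6,7,8-trimethoxychromane F1. Iodine–lithium exchange (t-BuLi, Et2O, −78 °C) should give {1-[(S)-6,7,8-trimethoxychroman-3-yl]ethenyl}lithium F2. Addition of F2 to commercial dimethyl squarate (3,4-dimethoxycyclobut-3-ene-1,2-dione) at −78 °C should give 4-hydroxy-2,3-dimethoxy-4-{1-[(S)-6,7,8-trimethoxychroman-3-yl]ethenyl}cyclobut-2-en-1-one F3. Thermolysis of F3 in toluene (Moore rearrangement, closing the ring on the CH side) comes back to the route at hydroquinone 19, which the Ag2O treatment of step 11 takes to 20.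

2. Step 9. Chloride may return to the ring at the other allylic end and isomerise 12, or the strained dione may be opened by water. Fallback: set out from alkyne 9 and build the dione by double carbonylation instead of cycloaddition and hydrolysis. A reactive iron carbonyl species (Fe(CO)5, NaBH4, AcOH, THF, rt) should take up the alkyne to give a maleoyl iron complex, formulated as tetracarbonyl{2-[(S)-6,7,8-trimethoxychroman-3-yl]-1,4-dioxobut-2-ene-1,4-diyl}iron F4. Oxidative decomplexation (CuCl2·2H2O, acetone) should close it and come back to the route at dione 13.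

3. Step 4. The hydrogenation may be slow on this electron-rich trisubstituted alkene, or give insufficient enantioselectivity or the wrong sense. Fallback: set out from acid 5 and separate instead of induce. Hydrogenation over Pd/C (H2, EtOAc) should give racemic 6,7,8-trimethoxychromane-3-carboxylic acid F5. Crystallisation with 1-phenylethylamine (the antipode whose less soluble salt is that of the R acid) should give the salt 1-phenylethylammonium (R)-6,7,8-trimethoxychromane-3-carboxylate F6. Acidification of F6 comes back to the route at acid 6.

Further compounds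
F1 | step 10 | (R)-3-(1-iodoethenyl)-6,7,8-trimethoxychromane | C=C(I)[C@H]1COc2c(cc(OC)c(OC)c2OC)C1
F2 | step 10 | {1-[(S)-6,7,8-trimethoxychroman-3-yl]ethenyl}lithium | [Li]C(=C)[C@H]1COc2c(cc(OC)c(OC)c2OC)C1
F3 | step 10 | 4-hydroxy-2,3-dimethoxy-4-{1-[(S)-6,7,8-trimethoxychroman-3-yl]ethenyl}cyclobut-2-en-1-one | COC1=C(OC)C(O)(C(=C)[C@H]2COc3c(cc(OC)c(OC)c3OC)C2)C1=O
F4 | step 9 | tetracarbonyl{2-[(S)-6,7,8-trimethoxychroman-3-yl]-1,4-dioxobut-2-ene-1,4-diyl}iron | O=C1C=C([C@H]2COc3c(cc(OC)c(OC)c3OC)C2)C(=O)[Fe]1(=C=O)(=C=O)(=C=O)=C=O
F5 | step 4 | racemic 6,7,8-trimethoxychromane-3-carboxylic acid | OC(=O)C1COc2c(cc(OC)c(OC)c2OC)C1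
F6 | step 4 | 1-phenylethylammonium (R)-6,7,8-trimethoxychromane-3-carboxylate (the structure does not show the hand of the amine) | [O-]C(=O)[C@H]1COc2c(cc(OC)c(OC)c2OC)C1.CC([NH3+])c1ccccc1
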